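The route builds the benzo ring (C4a, C5–C8, C8a) of the non-chlorinated isoflavone around a diaryl ether oxygen that is already in place. The feature used is the C8–O–aryl linkage of ring A in that half: C8 lies between oxygenated C7 and the fusion carbon C8a, so C5–C8 can come from a diene oxygenated at alternate carbons with the aryl ether at its end. In one operation such a diene, a 4-aryloxy-1,3-dimethoxy-1-silyloxybutadiene whose aryl group is the complete chlorinated isoflavone, adds to a 3-aryl-5-sulfinyl-4-pyranone, forming C8–C8a and C4a–C5. Loss of benzenesulfenic acid and methanol then aromatises the ring, and one global demethylation gives the target.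

Key step: step 9

Remark: 4-methoxyphenylacetyl chloride is taken as a purchased starting material; sulfoxide 7 is racemic and diene 15 is used as formed, because the sulfur centre and the diene geometry are both erased in step 9 and the target has no stereocentre.

Step 1
Reactants: 1 4-methoxyphenylacetyl chloride
Product: 3 1-chloro-3-(4-methoxyphenyl)propan-2-one, via diazoketone 2 (not isolated)
Conditions: Me3SiCHN2 (2 eq), THF/MeCN, 0 °C → rt; then HCl (4 M in dioxane), 0 °C
Reagents that add atoms: (trimethylsilyl)diazomethane C[Si](C)(C)C=[N+]=[N-]; hydrogen chloride Cl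
Why: C-acylation of the diazoalkane (first stage of an Arndt–Eistert sequence) followed by hydrochlorination of the α-diazoketone with loss of nitrogen is the standard route from arylacetyl chlorides to chloromethyl ketones, and the absence of an amine base keeps the enolisable acid chloride from forming a ketene.

Step 2
Reactants: 3 1-chloro-3-(4-methoxyphenyl)propan-2-one
Product: 4 1-(4-methoxyphenyl)-3-(phenylsulfanyl)propan-2-one
Conditions: PhSH (1.05 eq), K2CO3, acetone, 0 °C → rt
Reagents that add atoms: thiophenol Sc1ccccc1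
Why: SN2 displacement of an α-chloroketone by a soft thiolate is fast at low temperature and should outrun enolate side reactions of the ketone.

Step 3
Reactants: 4 1-(4-methoxyphenyl)-3-(phenylsulfanyl)propan-2-one
Product: 6 3-(4-methoxyphenyl)-5-(phenylsulfanyl)-4H-pyran-4-one, via bis-enaminone 5 (not isolated)
Conditions: Me2NCH(OMe)2 (5 eq), toluene, 110 °C; then 2 M aq. HCl, THF, 50 °C
Reagents that add atoms: N,N-dimethylformamide dimethyl acetal COC(OC)N(C)C; water O
Why: both methylene groups (benzylic and α-sulfanyl) are acidic enough for double aminomethylenation, and acid hydrolysis of one enamine followed by addition–elimination onto the other closes the 4-pyranone, a cyclocondensation known for 1,3-diarylacetones.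

Step 4
Reactants: 6 3-(4-methoxyphenyl)-5-(phenylsulfanyl)-4H-pyran-4-one
Product: 7 3-(4-methoxyphenyl)-5-(phenylsulfinyl)-4H-pyran-4-one (racemic at sulfur)
Conditions: mCPBA (1.0 eq), CH2Cl2, −40 → 0 °C
Reagents that add atoms: 3-chloroperoxybenzoic acid OOC(=O)c1cccc(Cl)c1
Why: sulfide-to-sulfoxide oxidation with one equivalent of peracid at low temperature is chemoselective, since the pyranone double bonds are electron-poor and the sulfoxide is oxidised further only slowly.

Step 5
Reactants: 8 3,5-dimethoxyphenol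
Product: 9 2-chloro-3,5-dimethoxyphenol
Conditions: SO2Cl2 (1.0 eq), CHCl3, 0 °C → rt
Reagents that add atoms: sulfuryl chloride O=S(=O)(Cl)Cl
Why: electrophilic aromatic chlorination of the phloroglucinol-type ring should take place at C2, ortho to the hydroxyl and para to a methoxy group, and the 4-chloro isomer expected as a side product is removed at this cheap stage by chromatography.

Step 6
Reactants: 9 2-chloro-3,5-dimethoxyphenol; 10 4-hydroxyphenylacetic acid
Product: 12 8-chloro-3-(4-hydroxyphenyl)-5,7-dimethoxy-4H-chromen-4-one, via deoxybenzoin 11 (not isolated)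
Conditions: BF3·OEt2 (neat), 85 °C; then DMF, MsCl, 0 → 70 °C; ice-water quench
Reagents that add atoms: N,N-dimethylformamide CN(C)C=O
Why: BF3-mediated Friedel–Crafts (Fries-type) C-acylation at C6, the only free position ortho to the phenol, gives the chelated deoxybenzoin, and the Vilsmeier-type iminium reagent from DMF and MsCl then formylates its methylene group and closes the pyranone ring in the same flask (one-pot deoxybenzoin route to isoflavones, which tolerates free phenols).

Step 7
Reactants: 12 8-chloro-3-(4-hydroxyphenyl)-5,7-dimethoxy-4H-chromen-4-one; 13 methyl (E)-4-chloro-3-methoxybut-2-enoate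
Product: 14 methyl (2E)-4-[4-(8-chloro-5,7-dimethoxy-4-oxo-4H-chromen-3-yl)phenoxy]-3-methoxybut-2-enoate
Conditions: K2CO3 (2 eq), KI (cat.), acetone, reflux
Reagents that add atoms: none
Why: Williamson ether synthesis by SN2 of the phenoxide at the primary allylic chloride makes the ether C–O bond at an unhindered sp3 carbon, while the β-methoxy enoate is a poor Michael acceptor and keeps its E geometry.

Step 8
Reactants: 14 methyl (2E)-4-[4-(8-chloro-5,7-dimethoxy-4-oxo-4H-chromen-3-yl)phenoxy]-3-methoxybut-2-enoate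
Product: 15 8-chloro-3-[4-({(1Z,3Z)-2,4-dimethoxy-4-[(trimethylsilyl)oxy]buta-1,3-dien-1-yl}oxy)phenyl]-5,7-dimethoxy-4H-chromen-4-one
Conditions: Me3SiCl (1.5 eq), LiN(SiMe3)2 (1.2 eq), THF, −78 → 0 °C; hexane, filtration under Ar, used crude
Reagents that add atoms: chlorotrimethylsilane C[Si](C)(C)Cl
Why: γ-deprotonation of the β-methoxy enoate at the CH2OAr group cis to the ester, its only sp3 C–H acid, and O-silylation of the dienolate is the standard preparation of 1,3-dialkoxy-1-silyloxybutadienes (Brassard-type dienes), and the hindered silylamide with in situ silyl chloride is too weak a base to metalate the isoflavone C2–H.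

Step 9
Reactants: 15 8-chloro-3-[4-({(1Z,3Z)-2,4-dimethoxy-4-[(trimethylsilyl)oxy]buta-1,3-dien-1-yl}oxy)phenyl]-5,7-dimethoxy-4H-chromen-4-one; 7 3-(4-methoxyphenyl)-5-(phenylsulfinyl)-4H-pyran-4-one
Product: 19 8-[4-(8-chloro-5,7-dimethoxy-4-oxo-4H-chromen-3-yl)phenoxy]-5-hydroxy-7-methoxy-3-(4-methoxyphenyl)-4H-chromen-4-one, via cycloadduct 16 (not isolated), via dihydrochromenone 17 (not isolated), via aryl silyl ether 18 (not isolated)
Conditions: 15 (1.3 eq), toluene, 0 → 25 °C; then 80 °C; then 1 M HCl, THF, rt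
Reagents that add atoms: none
Why: Proposed new method: the ketene-acetal diene 15 should add across C5=C6 of 7, the only pyranone double bond activated by both the C4 carbonyl and the sulfinyl group, either as a polarised [4+2] cycloaddition or as a vinylogous Michael addition whose zwitterion collapses onto the silyloxocarbenium carbon; both paths form C8–C8a and C4a–C5 and give the cis-fused adduct 16. The closest known reaction types are the cycloaddition–elimination–aromatisation of Brassard-type dienes with halo- or sulfinylquinones and the Diels–Alder reactions of chromones carrying a 3-acceptor group with siloxydienes, but a 3-sulfinyl-4-pyranone has not been combined with a 4-aryloxy ketene-acetal diene. The new carbocycle is closed by this [4+2] annulation and aromatises because the C4a sulfoxide and the cis 8a-H undergo thermal syn-elimination of benzenesulfenic acid (17), after which 1,4-loss of methanol from the C5 silyl methyl ketal and C8–H gives aryl silyl ether 18, hydrolysed on acidic work-up to the hydrogen-bonded 5-phenol. No stereocentre survives, since C4a, C5, C8, C8a and sulfur all lose their configuration, so endo/exo and facial selectivity do not matter. The step needs regioselectivity (aryloxy at C8, not C6) and site selectivity: the first should follow from the largest HOMO coefficient at the aryloxy-bearing terminus of the 1,3-dioxygenated diene matching the largest LUMO coefficient at C6 of the sulfinyl enone, the second from the lack of sulfinyl activation at C2=C3 of 7 and at the isoflavone of 15. Neutral thermal conditions without Lewis acid or fluoride are chosen so that any Michael-type intermediate stays O-silylated and the pyranone ring is not opened by retro-oxa-Michael cleavage.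

Step 10
Reactants: 19 8-[4-(8-chloro-5,7-dimethoxy-4-oxo-4H-chromen-3-yl)phenoxy]-5-hydroxy-7-methoxy-3-(4-methoxyphenyl)-4H-chromen-4-one
Product: 20 8-[4-(8-chloro-5,7-dihydroxy-4-oxo-4H-chromen-3-yl)phenoxy]-5,7-dihydroxy-3-(4-hydroxyphenyl)-4H-chromen-4-one
Conditions: BBr3 (12 eq), CH2Cl2, −78 °C → rt; MeOH, then H2O
Reagents that add atoms: none
Why: Lewis-acid-mediated SN2 demethylation of the four aryl methyl ethers leaves the diaryl ether, the aryl chloride and both pyranone rings untouched, and the anhydrous low-temperature conditions avoid the ring-opening and reclosure (Wessely–Moser isomerisation) that hot protic acids can cause in 5-hydroxy-8-substituted chromones.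

Compound list
1 | 4-methoxyphenylacetyl chloride | COc1ccc(CC(=O)Cl)cc1 | starting material
2 | 1-diazo-3-(4-methoxyphenyl)propan-2-one | COc1ccc(CC(=O)C=[N+]=[N-])cc1 | intermediate
3 | 1-chloro-3-(4-methoxyphenyl)propan-2-one | COc1ccc(CC(=O)CCl)cc1 | intermediate
4 | 1-(4-methoxyphenyl)-3-(phenylsulfanyl)propan-2-one | COc1ccc(CC(=O)CSc2ccccc2)cc1 | intermediate
5 | 1,5-bis(dimethylamino)-2-(4-methoxyphenyl)-4-(phenylsulfanyl)penta-1,4-dien-3-one (push-pull alkenes, geometry not fixed) | CN(C)C=C(c1ccc(OC)cc1)C(=O)C(=CN(C)C)Sc1ccccc1 | intermediate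
6 | 3-(4-methoxyphenyl)-5-(phenylsulfanyl)-4H-pyran-4-one | COc1ccc(-c2cocc(Sc3ccccc3)c2=O)cc1 | intermediate
7 | 3-(4-methoxyphenyl)-5-(phenylsulfinyl)-4H-pyran-4-one (racemic at sulfur) | COc1ccc(-c2cocc(S(=O)c3ccccc3)c2=O)cc1 | intermediate
8 | 3,5-dimethoxyphenol | COc1cc(O)cc(OC)c1 | starting material
9 | 2-chloro-3,5-dimethoxyphenol | COc1cc(O)c(Cl)c(OC)c1 | intermediate
10 | 4-hydroxyphenylacetic acid | OC(=O)Cc1ccc(O)cc1 | starting material
11 | 1-(3-chloro-2-hydroxy-4,6-dimethoxyphenyl)-2-(4-hydroxyphenyl)ethan-1-one | COc1cc(OC)c(C(=O)Cc2ccc(O)cc2)c(O)c1Cl | intermediate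
12 | 8-chloro-3-(4-hydroxyphenyl)-5,7-dimethoxy-4H-chromen-4-one | COc1cc(OC)c2c(=O)c(-c3ccc(O)cc3)coc2c1Cl | intermediate
13 | methyl (E)-4-chloro-3-methoxybut-2-enoate | COC(=O)/C=C(/OC)CCl | starting material
14 | methyl (2E)-4-[4-(8-chloro-5,7-dimethoxy-4-oxo-4H-chromen-3-yl)phenoxy]-3-methoxybut-2-enoate | COC(=O)/C=C(/OC)COc1ccc(cc1)-c1coc2c(Cl)c(OC)cc(OC)c2c1=O | intermediate
15 | 8-chloro-3-[4-({(1Z,3Z)-2,4-dimethoxy-4-[(trimethylsilyl)oxy]buta-1,3-dien-1-yl}oxy)phenyl]-5,7-dimethoxy-4H-chromen-4-one | COc1cc(OC)c2c(=O)c(-c3ccc(O/C=C(OC)/C=C(/OC)O[Si](C)(C)C)cc3)coc2c1Cl | intermediate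
16 | cis-fused cycloadduct: 8-[4-(8-chloro-5,7-dimethoxy-4-oxo-4H-chromen-3-yl)phenoxy]-5,7-dimethoxy-3-(4-methoxyphenyl)-4a-(phenylsulfinyl)-5-[(trimethylsilyl)oxy]-4a,5,8,8a-tetrahydro-4H-chromen-4-one (racemic; sulfinyl and 8a-H cis, relative configuration shown; mixture at C5, C8 and sulfur) | O=C1C(c2ccc(OC)cc2)=CO[C@H]2[C@]1(S(=O)c1ccccc1)C(OC)(O[Si](C)(C)C)C=C(OC)C2Oc1ccc(cc1)-c1coc2c(Cl)c(OC)cc(OC)c2c1=O | intermediate
17 | 8-[4-(8-chloro-5,7-dimethoxy-4-oxo-4H-chromen-3-yl)phenoxy]-5,7-dimethoxy-3-(4-methoxyphenyl)-5-[(trimethylsilyl)oxy]-5,8-dihydro-4H-chromen-4-one (mixture at C5 and C8) | O=C1C(c2ccc(OC)cc2)=COC2=C1C(OC)(O[Si](C)(C)C)C=C(OC)C2Oc1ccc(cc1)-c1coc2c(Cl)c(OC)cc(OC)c2c1=O | intermediate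
18 | 8-[4-(8-chloro-5,7-dimethoxy-4-oxo-4H-chromen-3-yl)phenoxy]-7-methoxy-3-(4-methoxyphenyl)-5-[(trimethylsilyl)oxy]-4H-chromen-4-one | O=c1c(-c2ccc(OC)cc2)coc2c(Oc3ccc(cc3)-c3coc4c(Cl)c(OC)cc(OC)c4c3=O)c(OC)cc(O[Si](C)(C)C)c12 | intermediate
19 | 8-[4-(8-chloro-5,7-dimethoxy-4-oxo-4H-chromen-3-yl)phenoxy]-5-hydroxy-7-methoxy-3-(4-methoxyphenyl)-4H-chromen-4-one | O=c1c(-c2ccc(Oc3c(OC)cc(O)c4c(=O)c(-c5ccc(OC)cc5)coc34)cc2)coc2c(Cl)c(OC)cc(OC)c12 | intermediate
20 | 8-[4-(8-chloro-5,7-dihydroxy-4-oxo-4H-chromen-3-yl)phenoxy]-5,7-dihydroxy-3-(4-hydroxyphenyl)-4H-chromen-4-one | O=c1c(-c2ccc(Oc3c(O)cc(O)c4c(=O)c(-c5ccc(O)cc5)coc34)cc2)coc2c(Cl)c(O)cc(O)c12 | target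

Total step count: 10. Longest linear sequence: 6 steps (8 → 9 → 12 → 14 → 15 → 19 → 20; the branch 1 → 3 → 4 → 6 → 7 → 19 → 20 is equally long).

Steps most likely to fail

Step 9 (Proposed new method). The cycloaddition may be too slow to outrun hydrolysis or O-to-C silyl migration of the diene, or a Michael-type intermediate may open the pyranone ring instead of closing the carbocycle. The fallback uses known chemistry, sets out from 12 and comes back to the route at 20. Purchased 5,7-dimethoxy-3-(4-methoxyphenyl)-4H-chromen-4-one F1 would be iodinated at C8, the usual site in 5,7-dialkoxychromones, with N-iodosuccinimide and CF3CO2H in MeCN to give 8-iodo-5,7-dimethoxy-3-(4-methoxyphenyl)-4H-chromen-4-one F2. Ullmann diaryl ether coupling of phenol 12 with F2 (CuI, picolinic acid, K3PO4, DMSO, 90 °C), a ligand-accelerated protocol that tolerates doubly ortho-substituted aryl iodides and leaves the aryl chloride alone, should give 8-[4-(8-chloro-5,7-dimethoxy-4-oxo-4H-chromen-3-yl)phenoxy]-5,7-dimethoxy-3-(4-methoxyphenyl)-4H-chromen-4-one F3. BBr3 under the conditions of step 10 would cleave its five methyl ethers to 20.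

Step 8. The amide base may attack or metalate the isoflavone, the dienolate may be C-silylated, or the ketene acetal may hydrolyse during isolation. The fallback sets out from 14 and comes back at 20, replacing kinetic deprotonation by soft enolisation of a more acidic substrate. Hydrolysis of the enol ether (1 M HCl, THF, rt) should give methyl 4-[4-(8-chloro-5,7-dimethoxy-4-oxo-4H-chromen-3-yl)phenoxy]-3-oxobutanoate F4. Double silylation with Me3SiOTf and Et3N in Et2O at 0 °C, which needs no strong base, should give 8-chloro-3-[4-({(1Z,3Z)-4-methoxy-2,4-bis[(trimethylsilyl)oxy]buta-1,3-dien-1-yl}oxy)phenyl]-5,7-dimethoxy-4H-chromen-4-one F5, a member of the known 4-aryloxy-1,3-bis(silyloxy)diene class. With 7 under the conditions of step 9 it would pass through cycloadduct F6, dihydrochromenone F7 and bis(silyl ether) F8 to 8-[4-(8-chloro-5,7-dimethoxy-4-oxo-4H-chromen-3-yl)phenoxy]-5,7-dihydroxy-3-(4-methoxyphenyl)-4H-chromen-4-one F9. Its three remaining methyl ethers would be cleaved with BBr3 as in step 10 to give 20.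

Step 5. Chlorination may be poorly selective between C2 and C4, or run on to a dichloride. The fallback sets out from 8 and comes back at 9, fixing the site by directed metalation. Carbamoylation (Et2NCOCl, K2CO3, MeCN, reflux) gives 3,5-dimethoxyphenyl diethylcarbamate F10. Directed ortho-lithiation (s-BuLi, TMEDA, THF, −78 °C) at the position between the carbamate and a methoxy group gives [2-(diethylcarbamoyloxy)-4,6-dimethoxyphenyl]lithium F11, which is trapped with C2Cl6 as 2-chloro-3,5-dimethoxyphenyl diethylcarbamate F12. KOH in EtOH at reflux, then aqueous HCl, releases 9.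

Further compounds
F1 | step 9 | 5,7-dimethoxy-3-(4-methoxyphenyl)-4H-chromen-4-one | COc1ccc(cc1)-c1coc2cc(OC)cc(OC)c2c1=O
F2 | step 9 | 8-iodo-5,7-dimethoxy-3-(4-methoxyphenyl)-4H-chromen-4-one | COc1ccc(cc1)-c1coc2c(I)c(OC)cc(OC)c2c1=O
F3 | step 9 | 8-[4-(8-chloro-5,7-dimethoxy-4-oxo-4H-chromen-3-yl)phenoxy]-5,7-dimethoxy-3-(4-methoxyphenyl)-4H-chromen-4-one | O=c1c(-c2ccc(Oc3c(OC)cc(OC)c4c(=O)c(-c5ccc(OC)cc5)coc34)cc2)coc2c(Cl)c(OC)cc(OC)c12
F4 | step 8 | methyl 4-[4-(8-chloro-5,7-dimethoxy-4-oxo-4H-chromen-3-yl)phenoxy]-3-oxobutanoate | COC(=O)CC(=O)COc1ccc(cc1)-c1coc2c(Cl)c(OC)cc(OC)c2c1=O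
F5 | step 8 | 8-chloro-3-[4-({(1Z,3Z)-4-methoxy-2,4-bis[(trimethylsilyl)oxy]buta-1,3-dien-1-yl}oxy)phenyl]-5,7-dimethoxy-4H-chromen-4-one | COc1cc(OC)c2c(=O)c(-c3ccc(O/C=C(O[Si](C)(C)C)/C=C(/OC)O[Si](C)(C)C)cc3)coc2c1Cl
F6 | step 8 | cis-fused cycloadduct: 8-[4-(8-chloro-5,7-dimethoxy-4-oxo-4H-chromen-3-yl)phenoxy]-5-methoxy-3-(4-methoxyphenyl)-4a-(phenylsulfinyl)-5,7-bis[(trimethylsilyl)oxy]-4a,5,8,8a-tetrahydro-4H-chromen-4-one (racemic, relative configuration at the ring fusion shown) | O=C1C(c2ccc(OC)cc2)=CO[C@H]2[C@]1(S(=O)c1ccccc1)C(OC)(O[Si](C)(C)C)C=C(O[Si](C)(C)C)C2Oc1ccc(cc1)-c1coc2c(Cl)c(OC)cc(OC)c2c1=O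
F7 | step 8 | 8-[4-(8-chloro-5,7-dimethoxy-4-oxo-4H-chromen-3-yl)phenoxy]-5-methoxy-3-(4-methoxyphenyl)-5,7-bis[(trimethylsilyl)oxy]-5,8-dihydro-4H-chromen-4-one | O=C1C(c2ccc(OC)cc2)=COC2=C1C(OC)(O[Si](C)(C)C)C=C(O[Si](C)(C)C)C2Oc1ccc(cc1)-c1coc2c(Cl)c(OC)cc(OC)c2c1=O
F8 | step 8 | 8-[4-(8-chloro-5,7-dimethoxy-4-oxo-4H-chromen-3-yl)phenoxy]-3-(4-methoxyphenyl)-5,7-bis[(trimethylsilyl)oxy]-4H-chromen-4-one | O=c1c(-c2ccc(OC)cc2)coc2c(Oc3ccc(cc3)-c3coc4c(Cl)c(OC)cc(OC)c4c3=O)c(O[Si](C)(C)C)cc(O[Si](C)(C)C)c12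
F9 | step 8 | 8-[4-(8-chloro-5,7-dimethoxy-4-oxo-4H-chromen-3-yl)phenoxy]-5,7-dihydroxy-3-(4-methoxyphenyl)-4H-chromen-4-one | O=c1c(-c2ccc(Oc3c(O)cc(O)c4c(=O)c(-c5ccc(OC)cc5)coc34)cc2)coc2c(Cl)c(OC)cc(OC)c12
F10 | step 5 | 3,5-dimethoxyphenyl diethylcarbamate | CCN(CC)C(=O)Oc1cc(OC)cc(OC)c1
F11 | step 5 | [2-(diethylcarbamoyloxy)-4,6-dimethoxyphenyl]lithium | CCN(CC)C(=O)Oc1cc(OC)cc(OC)c1[Li]
F12 | step 5 | 2-chloro-3,5-dimethoxyphenyl diethylcarbamate | CCN(CC)C(=O)Oc1cc(OC)cc(OC)c1Cl
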